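**Retrosynthetic overview**
1. Kushenol V ⇐ its 2',4'-bis-TBS ether (mild fluoride release at the end).
2. Bis-TBS flavanone ⇐ one acyclic (S)-δ-hydroxy-diketo-dioxinone. In one flask ring C closes first (cyclodehydration onto the C8a carbonyl), then ring A (dioxinone → acylketene → 6π closure onto C4a). Closing ring C first fixes the prenyl group at C6.
3. Acyclic chain ⇐ Claisen union of an (S)-β-hydroxy thioester (ring B plus C2–C4) with the dianion of a 5-prenyl keto-dioxinone (C4a, C8a, C8, C7, C6, C5).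
4. (S)-Thioester ⇐ catalytic asymmetric Mukaiyama aldol on the bis-TBS aldehyde (sets the only stereocenter). Keto-dioxinone ⇐ 2,2,6-trimethyl-1,3-dioxin-4-one by C5 iodination, Stille prenylation and γ-acetylation.
5. Ring order: ring B is bought, then ring C, then ring A (C and A in the same operation).

Assumption: 2,4-dihydroxy-5-methoxybenzaldehyde, 1-(tert-butylthio)-1-(trimethylsilyloxy)ethene and tributyl(3-methylbut-2-en-1-yl)stannane are bought as catalogue compounds.

**Step 1**
Reactants: 1 2,4-dihydroxy-5-methoxybenzaldehyde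
Product: 2 2,4-bis(tert-butyldimethylsilyloxy)-5-methoxybenzaldehyde
Conditions: TBSCl (2.5 equiv), imidazole (5 equiv), DMF, 23 °C
Reagents that add atoms: tert-butyldimethylsilyl chloride, CC(C)(C)[Si](C)(C)Cl
Why: Imidazole-promoted O-silylation masks both phenols as base-stable, fluoride-labile aryl silyl ethers, so the aldehyde is the only electrophile and no phenoxide can later open the flavanone; no stereocenter is involved.

**Step 2**
Reactants: 2 2,4-bis(tert-butyldimethylsilyloxy)-5-methoxybenzaldehyde; 3 1-(tert-butylthio)-1-(trimethylsilyloxy)ethene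
Product: 5 S-tert-butyl (3S)-3-[2,4-bis(tert-butyldimethylsilyloxy)-5-methoxyphenyl]-3-hydroxypropanethioate, via TMS ether 4 (not isolated)
Conditions: (S)-BINOL (20 mol %), Ti(OiPr)4 (20 mol %), 4 Å MS, Et2O, −20 °C; then 1 M HCl, THF, 0 °C
Reagents that add atoms: none
Why: Keck-type BINOL–titanium Mukaiyama aldol in which the (S)-ligand, by analogy with benzaldehyde, directs the silyl ketene thioacetal to the Si face of the aldehyde and so sets the future C2 as (S); silyl transfer gives 4, which is hydrolysed to 5 (ee raised by one crystallisation if needed).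

**Step 3**
Reactants: 6 2,2,6-trimethyl-4H-1,3-dioxin-4-one
Product: 7 5-iodo-2,2,6-trimethyl-4H-1,3-dioxin-4-one
Conditions: NIS (1.1 equiv), AcOH, 23 °C, dark
Reagents that add atoms: N-iodosuccinimide, O=C1CCC(=O)N1I
Why: Electrophilic α-iodination of the push–pull enol ether occurs at C5, the only nucleophilic carbon of the dioxinone; no stereocenter.

**Step 4**
Reactants: 7 5-iodo-2,2,6-trimethyl-4H-1,3-dioxin-4-one; 8 tributyl(3-methylbut-2-en-1-yl)stannane
Product: 9 2,2,6-trimethyl-5-(3-methylbut-2-en-1-yl)-4H-1,3-dioxin-4-one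
Conditions: Pd2(dba)3 (2.5 mol %), AsPh3 (10 mol %), CuI (10 mol %), DMF, 40 °C
Reagents that add atoms: none
Why: Stille coupling of the α-iodo enone-type vinyl iodide with the allylic stannane; reductive elimination from the less hindered σ-allyl palladium terminus delivers the linear prenyl group under acid-free conditions that spare the trisubstituted alkene.

**Step 5**
Reactants: 9 2,2,6-trimethyl-5-(3-methylbut-2-en-1-yl)-4H-1,3-dioxin-4-one
Product: 11 2,2-dimethyl-5-(3-methylbut-2-en-1-yl)-6-(2-oxopropyl)-4H-1,3-dioxin-4-one, via lithium dienolate 10 (not isolated)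
Conditions: 9 (2.0 equiv), LiN(SiMe3)2 (2.0 equiv), THF, −78 °C; then AcCl (1.0 equiv), −78 °C; 1 M HCl quench
Reagents that add atoms: acetyl chloride, CC(=O)Cl
Why: γ-Deprotonation of the 6-methyl group gives the dioxinone dienolate, which is C-acylated at the γ-carbon (vinylogous Claisen acylation); the second equivalent of dienolate deprotonates the more acidic product and is recovered as 9.

**Step 6**
Reactants: 11 2,2-dimethyl-5-(3-methylbut-2-en-1-yl)-6-(2-oxopropyl)-4H-1,3-dioxin-4-one; 5 S-tert-butyl (3S)-3-[2,4-bis(tert-butyldimethylsilyloxy)-5-methoxyphenyl]-3-hydroxypropanethioate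
Product: 14 6-{(6S)-6-[2,4-bis(tert-butyldimethylsilyloxy)-5-methoxyphenyl]-6-hydroxy-2,4-dioxohexyl}-2,2-dimethyl-5-(3-methylbut-2-en-1-yl)-4H-1,3-dioxin-4-one, via dilithio dianion 12 (not isolated), via lithium alkoxide 13 (not isolated)
Conditions: 11 (2.2 equiv), LiN(iPr)2 (4.4 equiv), THF, −78 → −40 °C; add 5 (1.0 equiv) pre-treated with LiN(iPr)2 (1.0 equiv) at −78 °C; −78 → −40 °C; AcOH, −78 °C
Reagents that add atoms: none
Why: Claisen-type acylation of a 1,3-dicarbonyl dianion (Huckin–Weiler type) in which the last-formed terminal carbanion of 12 attacks the thioester; the lithium alkoxide 13 suppresses α-deprotonation and elimination, and the cold temperature avoids retro-aldol so the (S) carbinol is untouched.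

**Step 7**
Reactants: 14 6-{(6S)-6-[2,4-bis(tert-butyldimethylsilyloxy)-5-methoxyphenyl]-6-hydroxy-2,4-dioxohexyl}-2,2-dimethyl-5-(3-methylbut-2-en-1-yl)-4H-1,3-dioxin-4-one
Product: 18 (2S)-2-[2,4-bis(tert-butyldimethylsilyloxy)-5-methoxyphenyl]-5,7-dihydroxy-6-(3-methylbut-2-en-1-yl)chroman-4-one, via dihydropyranone 15 (not isolated), via acylketene 16 (not isolated), via cyclohexadienone 17 (not isolated)
Conditions: pyridinium p-toluenesulfonate (10 mol %), 4 Å MS, PhMe (5 mM), 40 °C, 2 h; then 110 °C, 4 h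
Reagents that add atoms: none
Why: Proposed new method: the weak acid closes ring C by hemiketalisation and dehydration of the δ-hydroxy-β-diketone (the C2–O bond is never broken, so (S) is retained; the C5 prenyl group blocks the usual aldol aromatisation of diketo-dioxinones), which locks the C8a oxygen as an enol ether so that the acylketene 16 released at 110 °C by retro-[4+2] loss of acetone cannot lactonise to a 2-pyrone, and its C7 enol, a 3-hydroxydienylketene, instead undergoes 6π-electrocyclisation onto C4a to give 17, which tautomerises to ring A with the prenyl group fixed at C6; the closest known reaction types are the dienylketene 6π closure of the Danheiser benzannulation and the thermal dioxinone-to-acylketene aromatisations used for resorcylates.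

**Step 8**
Reactants: 18 (2S)-2-[2,4-bis(tert-butyldimethylsilyloxy)-5-methoxyphenyl]-5,7-dihydroxy-6-(3-methylbut-2-en-1-yl)chroman-4-one
Product: 19 Kushenol V, (2S)-2-(2,4-dihydroxy-5-methoxyphenyl)-5,7-dihydroxy-6-(3-methylbut-2-en-1-yl)-2,3-dihydro-4H-chromen-4-one
Conditions: KHF2 (5 equiv), MeOH, 23 °C
Reagents that add atoms: none
Why: Bifluoride cleavage of aryl silyl ethers under mildly acidic conditions frees both ring B phenols without generating phenoxide, so the base-triggered retro-oxa-Michael racemisation of C2 and acid-induced cyclisation of the prenyl group are both avoided.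

**Compound list**
1 | 2,4-dihydroxy-5-methoxybenzaldehyde | COc1cc(C=O)c(O)cc1O | starting material
2 | 2,4-bis(tert-butyldimethylsilyloxy)-5-methoxybenzaldehyde | COc1cc(C=O)c(O[Si](C)(C)C(C)(C)C)cc1O[Si](C)(C)C(C)(C)C | intermediate
3 | 1-(tert-butylthio)-1-(trimethylsilyloxy)ethene | C=C(O[Si](C)(C)C)SC(C)(C)C | starting material
4 | S-tert-butyl (3S)-3-[2,4-bis(tert-butyldimethylsilyloxy)-5-methoxyphenyl]-3-(trimethylsilyloxy)propanethioate | COc1cc([C@@H](O[Si](C)(C)C)CC(=O)SC(C)(C)C)c(O[Si](C)(C)C(C)(C)C)cc1O[Si](C)(C)C(C)(C)C | intermediate (not isolated)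
5 | S-tert-butyl (3S)-3-[2,4-bis(tert-butyldimethylsilyloxy)-5-methoxyphenyl]-3-hydroxypropanethioate | COc1cc([C@@H](O)CC(=O)SC(C)(C)C)c(O[Si](C)(C)C(C)(C)C)cc1O[Si](C)(C)C(C)(C)C | intermediate
6 | 2,2,6-trimethyl-4H-1,3-dioxin-4-one | CC1=CC(=O)OC(C)(C)O1 | starting material
7 | 5-iodo-2,2,6-trimethyl-4H-1,3-dioxin-4-one | CC1=C(I)C(=O)OC(C)(C)O1 | intermediate
8 | tributyl(3-methylbut-2-en-1-yl)stannane | CCCC[Sn](CCCC)(CCCC)CC=C(C)C | starting material
9 | 2,2,6-trimethyl-5-(3-methylbut-2-en-1-yl)-4H-1,3-dioxin-4-one | CC1=C(CC=C(C)C)C(=O)OC(C)(C)O1 | intermediate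
10 | lithium 2,2-dimethyl-6-methylidene-5-(3-methylbut-2-en-1-yl)-6H-1,3-dioxin-4-olate (γ-dienolate of 9) | [Li+].C=C1OC(C)(C)OC([O-])=C1CC=C(C)C | intermediate (not isolated)
11 | 2,2-dimethyl-5-(3-methylbut-2-en-1-yl)-6-(2-oxopropyl)-4H-1,3-dioxin-4-one | CC(=O)CC1=C(CC=C(C)C)C(=O)OC(C)(C)O1 | intermediate
12 | dilithium dianion of 11 (deprotonated at the dioxinone-flanked CH2 and at the terminal CH3) | [Li+].[Li+].C=C([O-])C=C1OC(C)(C)OC([O-])=C1CC=C(C)C | intermediate (not isolated)
13 | lithium alkoxide of 5 | [Li+].COc1cc([C@@H]([O-])CC(=O)SC(C)(C)C)c(O[Si](C)(C)C(C)(C)C)cc1O[Si](C)(C)C(C)(C)C | intermediate (not isolated)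
14 | 6-{(6S)-6-[2,4-bis(tert-butyldimethylsilyloxy)-5-methoxyphenyl]-6-hydroxy-2,4-dioxohexyl}-2,2-dimethyl-5-(3-methylbut-2-en-1-yl)-4H-1,3-dioxin-4-one (drawn as the triketo tautomer) | COc1cc([C@@H](O)CC(=O)CC(=O)CC2=C(CC=C(C)C)C(=O)OC(C)(C)O2)c(O[Si](C)(C)C(C)(C)C)cc1O[Si](C)(C)C(C)(C)C | intermediate
15 | 6-{[(2S)-2-[2,4-bis(tert-butyldimethylsilyloxy)-5-methoxyphenyl]-4-oxo-3,4-dihydro-2H-pyran-6-yl]methyl}-2,2-dimethyl-5-(3-methylbut-2-en-1-yl)-4H-1,3-dioxin-4-one | COc1cc([C@@H]2CC(=O)C=C(CC3=C(CC=C(C)C)C(=O)OC(C)(C)O3)O2)c(O[Si](C)(C)C(C)(C)C)cc1O[Si](C)(C)C(C)(C)C | intermediate (not isolated)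
16 | 4-[(2S)-2-[2,4-bis(tert-butyldimethylsilyloxy)-5-methoxyphenyl]-4-oxo-3,4-dihydro-2H-pyran-6-yl]-2-(3-methylbut-2-en-1-yl)but-1-ene-1,3-dione (acylketene) | COc1cc([C@@H]2CC(=O)C=C(CC(=O)C(CC=C(C)C)=C=O)O2)c(O[Si](C)(C)C(C)(C)C)cc1O[Si](C)(C)C(C)(C)C | intermediate (not isolated)
17 | (2S)-2-[2,4-bis(tert-butyldimethylsilyloxy)-5-methoxyphenyl]-7-hydroxy-6-(3-methylbut-2-en-1-yl)-2,3-dihydro-4H-chromene-4,5(4aH)-dione (C4a configuration undefined, lost on tautomerisation) | COc1cc([C@@H]2CC(=O)C3C(=O)C(CC=C(C)C)=C(O)C=C3O2)c(O[Si](C)(C)C(C)(C)C)cc1O[Si](C)(C)C(C)(C)C | intermediate (not isolated)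
18 | (2S)-2-[2,4-bis(tert-butyldimethylsilyloxy)-5-methoxyphenyl]-5,7-dihydroxy-6-(3-methylbut-2-en-1-yl)chroman-4-one | COc1cc([C@@H]2CC(=O)c3c(cc(O)c(CC=C(C)C)c3O)O2)c(O[Si](C)(C)C(C)(C)C)cc1O[Si](C)(C)C(C)(C)C | intermediate
19 | Kushenol V, (2S)-2-(2,4-dihydroxy-5-methoxyphenyl)-5,7-dihydroxy-6-(3-methylbut-2-en-1-yl)-2,3-dihydro-4H-chromen-4-one | COc1cc([C@@H]2CC(=O)c3c(cc(O)c(CC=C(C)C)c3O)O2)c(O)cc1O | target

**Totals**
Total step count: 8.
Longest linear sequence: 6 steps (6 → 7 → 9 → 11 → 14 → 18 → 19, steps 3–8).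

**Three steps most likely to fail**

Step 7 (key double ring closure). The acylketene may dimerise or fail to close onto C4a, or incomplete closure of ring C may let the C8a enol lactonise to a 2-pyrone. The fallback sets out from 14 and returns at 18, replacing the pericyclic closure by an ionic one. Compound 14 is cyclodehydrated with pyridinium p-toluenesulfonate in CH2Cl2 at 23 °C and the dihydropyranone 15 is isolated. Heating 15 in toluene with methanol (5 equiv) at 110 °C traps the acylketene as the methyl β-keto ester F1. F1 is then closed by a Claisen-type (Dieckmann) condensation with Mg(OMe)2 in MeOH at 0 → 23 °C, followed by a pH 5 buffer, to give 18. The ee is checked by chiral HPLC because this variant exposes C3 to base.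

Step 6 (polyanion Claisen with a free carbinol). Proton transfer to the dianion or retro-aldol of the lithium aldolate may cut yield or ee. The fallback sets out from 5 and returns at 14, using aldol addition and oxidation in place of acylation. Compound 5 is converted with TESOTf and 2,6-lutidine into the triethylsilyl ether F2. The thioester is reduced with i-Bu2AlH in CH2Cl2 at −78 °C to the aldehyde F3. Dianion 12 is added at −78 °C to give the β-hydroxy ketone F4 as a mixture of carbinol epimers. Dess–Martin periodinane oxidises it to the silyl-protected diketone F5, and pyridinium p-toluenesulfonate in MeOH at 0 °C removes the triethylsilyl group to give 14.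

Step 2 (asymmetric aldol on an electron-rich, ortho-silyloxy aldehyde). Conversion or ee may be low. The fallback sets out from 2 and returns at 5, setting the stereocenter by reduction instead of by C–C bond formation. LiCH2C(O)StBu (from S-tert-butyl thioacetate and LiN(iPr)2, THF, −78 °C) is added to 2 to give the racemic aldol F6. Dess–Martin periodinane gives the β-keto thioester F7. Asymmetric transfer hydrogenation with RuCl[(S,S)-TsDPEN](p-cymene) in HCO2H–Et3N, which gives (S) benzylic alcohols from aryl ketones, delivers 5.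

**Further compounds**
F1 | step 7 | methyl 2-{2-[(2S)-2-[2,4-bis(tert-butyldimethylsilyloxy)-5-methoxyphenyl]-4-oxo-3,4-dihydro-2H-pyran-6-yl]acetyl}-5-methylhex-4-enoate (epimers at the ester α-carbon) | COc1cc([C@@H]2CC(=O)C=C(CC(=O)C(CC=C(C)C)C(=O)OC)O2)c(O[Si](C)(C)C(C)(C)C)cc1O[Si](C)(C)C(C)(C)C
F2 | step 6 | S-tert-butyl (3S)-3-[2,4-bis(tert-butyldimethylsilyloxy)-5-methoxyphenyl]-3-(triethylsilyloxy)propanethioate | COc1cc([C@@H](O[Si](CC)(CC)CC)CC(=O)SC(C)(C)C)c(O[Si](C)(C)C(C)(C)C)cc1O[Si](C)(C)C(C)(C)C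
F3 | step 6 | (3S)-3-[2,4-bis(tert-butyldimethylsilyloxy)-5-methoxyphenyl]-3-(triethylsilyloxy)propanal | COc1cc([C@@H](O[Si](CC)(CC)CC)CC=O)c(O[Si](C)(C)C(C)(C)C)cc1O[Si](C)(C)C(C)(C)C
F4 | step 6 | 6-{(6S)-6-[2,4-bis(tert-butyldimethylsilyloxy)-5-methoxyphenyl]-4-hydroxy-2-oxo-6-(triethylsilyloxy)hexyl}-2,2-dimethyl-5-(3-methylbut-2-en-1-yl)-4H-1,3-dioxin-4-one (epimers at C4 of the hexyl chain) | COc1cc([C@@H](O[Si](CC)(CC)CC)CC(O)CC(=O)CC2=C(CC=C(C)C)C(=O)OC(C)(C)O2)c(O[Si](C)(C)C(C)(C)C)cc1O[Si](C)(C)C(C)(C)C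
F5 | step 6 | 6-{(6S)-6-[2,4-bis(tert-butyldimethylsilyloxy)-5-methoxyphenyl]-2,4-dioxo-6-(triethylsilyloxy)hexyl}-2,2-dimethyl-5-(3-methylbut-2-en-1-yl)-4H-1,3-dioxin-4-one | COc1cc([C@@H](O[Si](CC)(CC)CC)CC(=O)CC(=O)CC2=C(CC=C(C)C)C(=O)OC(C)(C)O2)c(O[Si](C)(C)C(C)(C)C)cc1O[Si](C)(C)C(C)(C)C
F6 | step 2 | S-tert-butyl 3-[2,4-bis(tert-butyldimethylsilyloxy)-5-methoxyphenyl]-3-hydroxypropanethioate (racemic) | COc1cc(C(O)CC(=O)SC(C)(C)C)c(O[Si](C)(C)C(C)(C)C)cc1O[Si](C)(C)C(C)(C)C
F7 | step 2 | S-tert-butyl 3-[2,4-bis(tert-butyldimethylsilyloxy)-5-methoxyphenyl]-3-oxopropanethioate | COc1cc(C(=O)CC(=O)SC(C)(C)C)c(O[Si](C)(C)C(C)(C)C)cc1O[Si](C)(C)C(C)(C)C
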